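## Retrosynthetic overview

- **Feature.** Ring atoms C5, C6, C7, C8, C8a and C4a of the tetrahydrochromone correspond to C1–C6 of β-D-glucose, so (5R,6S,7R,8S) is sugar C1–C4. The 1,3-cis oxygens O5 and O7, tied by C7' and C6' of the aromatic chromone into the 2,5-dioxabicyclo[4.3.1]decane, are the sugar's O1 and O3.
- **Endgame.** The heterocycle of chromone B comes last, by carbonylative alkyne annulation of an o-iodophenol. Pyranone A comes before it, from the C8a ketone (as its silyl enol ether) and an acylketene.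
- **Key disconnection, C4a–C5.** The bridged cyclohexanone arises from an O1,O3-arylene-bridged 6-deoxyhex-5-enopyranoside by a TiCl3(OiPr)-induced carbocyclic rearrangement that keeps the aglycone.
- **Bridged pyranoside.** O3–aryl bond by SNAr on diacetone-D-glucose, nitro to phenol, intramolecular β-glycosylation, then elimination of the C6 iodide.
- **Ring order.** Pyranose, benzodioxepine, carbocycle, pyranone A, chromone B.

Key step: step 11

Remark: O2 and O4 of the sugar carry TBS (tert-butyldimethylsilyl) ethers rather than benzyl ethers, so that no stoichiometric strong base meets the 2-OH lying anti to the anomeric aryloxide, the aryl benzyl ether can be removed alone and the last step is a fluoride deprotection; salts formed by mere deprotonation of a numbered compound are not numbered.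

## Route

Step 1
Reactants: 1 4-fluoro-3-nitrophenol
Product: 2 4-(benzyloxy)-1-fluoro-2-nitrobenzene
Conditions: BnBr, K2CO3, acetone, rt to 50 °C
Reagents that add atoms: benzyl bromide, BrCc1ccccc1
Why: Williamson etherification of the acidic nitrophenol under carbonate, mild enough to leave the activated C–F bond for step 2.

Step 2
Reactants: 3 1,2:5,6-di-O-isopropylidene-α-D-glucofuranose (diacetone-D-glucose); 2 4-(benzyloxy)-1-fluoro-2-nitrobenzene
Product: 4 3-O-[4-(benzyloxy)-2-nitrophenyl]-1,2:5,6-di-O-isopropylidene-α-D-glucofuranose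
Conditions: NaH, THF/DMF, 0 °C to rt
Reagents that add atoms: none
Why: Nucleophilic aromatic substitution (addition–elimination) in which the only free hydroxyl, O3, displaces the fluoride ortho to the nitro group, which lays down the future O7–C6' ether with the benzyloxy group para to it and leaves the sugar C3–O bond and its configuration untouched.

Step 3
Reactants: 4 3-O-[4-(benzyloxy)-2-nitrophenyl]-1,2:5,6-di-O-isopropylidene-α-D-glucofuranose
Product: 6 1,2,4,6-tetra-O-acetyl-3-O-[4-(benzyloxy)-2-nitrophenyl]-β-D-glucopyranose, via free 3-O-aryl-D-glucopyranose 5 (not isolated)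
Conditions: TFA/H2O (9:1), rt; evaporate with toluene; then Ac2O, NaOAc, 100 °C
Reagents that add atoms: acetic anhydride, CC(=O)OC(C)=O
Why: Acid hydrolysis of both acetonides lets the sugar relax to the pyranose, and acetylation under NaOAc (fast mutarotation, more reactive equatorial anomeric hydroxyl) should give mainly the β-tetraacetate, the anomer that ionises best with anchimeric help in step 6.

Step 4
Reactants: 6 1,2,4,6-tetra-O-acetyl-3-O-[4-(benzyloxy)-2-nitrophenyl]-β-D-glucopyranose
Product: 7 1,2,4,6-tetra-O-acetyl-3-O-[2-amino-4-(benzyloxy)phenyl]-β-D-glucopyranose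
Conditions: Zn, AcOH/THF, 0 °C to rt
Reagents that add atoms: none
Why: Dissolving-metal reduction of the nitroarene spares the acetates and the aryl benzyl ether, which catalytic hydrogenation would endanger.

Step 5
Reactants: 7 1,2,4,6-tetra-O-acetyl-3-O-[2-amino-4-(benzyloxy)phenyl]-β-D-glucopyranose
Product: 9 1,2,4,6-tetra-O-acetyl-3-O-[4-(benzyloxy)-2-hydroxyphenyl]-β-D-glucopyranose, via arenediazonium hydrogen sulfate 8 (not isolated)
Conditions: NaNO2, aq H2SO4, MeCN, 0 °C; then Cu(NO3)2·3H2O (large excess), Cu2O, H2O, rt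
Reagents that add atoms: water, O (phenol oxygen); sodium nitrite, [Na+].[O-]N=O, and sulfuric acid, OS(=O)(=O)O (atoms held only in 8)
Why: Diazotisation followed by a copper-mediated Sandmeyer-type hydroxylation, in which the aryl radical is captured by divalent copper and water at room temperature, avoids the boiling acid of the classical phenol synthesis so that all four acetates should survive.

Step 6
Reactants: 9 1,2,4,6-tetra-O-acetyl-3-O-[4-(benzyloxy)-2-hydroxyphenyl]-β-D-glucopyranose
Product: 10 2,4,6-tri-O-acetyl-1,3-O-[4-(benzyloxy)-1,2-phenylene]-β-D-glucopyranose (phenylene C1 on O3, C2 on O1)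
Conditions: BF3·OEt2, 4 Å molecular sieves, CH2Cl2 (high dilution), 0 °C to rt
Reagents that add atoms: none
Why: Helferich-type Lewis-acid glycosylation of a phenol by a glycosyl acetate, run intramolecularly, in which the participating 2-O-acetyl group covers the α face, the phenol hanging from the β-oriented O3 can reach C1 only from the β face once O3 turns axial, and dilution plus release of acetic acid favour the seven-membered dioxepine; this sets the β-anomeric centre.

Step 7
Reactants: 10 2,4,6-tri-O-acetyl-1,3-O-[4-(benzyloxy)-1,2-phenylene]-β-D-glucopyranose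
Product: 11 1,3-O-[4-(benzyloxy)-1,2-phenylene]-β-D-glucopyranose
Conditions: NaOMe (cat.), MeOH, 0 °C; Amberlite IR-120 (H+)
Reagents that add atoms: none
Why: Zemplén transesterification, whose catalytic methoxide at 0 °C is far from the hot concentrated alkali needed to expel an aryloxide from a glycoside through its 2-alkoxide.

Step 8
Reactants: 11 1,3-O-[4-(benzyloxy)-1,2-phenylene]-β-D-glucopyranose
Product: 12 1,3-O-[4-(benzyloxy)-1,2-phenylene]-6-deoxy-6-iodo-β-D-glucopyranose
Conditions: I2, PPh3, imidazole, THF, rt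
Reagents that add atoms: iodine, II
Why: Garegg–Samuelsson (Appel-type) iodination, selective for the only primary hydroxyl because SN2 displacement of the alkoxyphosphonium ion at the two axial secondary carbinols is much slower.

Step 9
Reactants: 12 1,3-O-[4-(benzyloxy)-1,2-phenylene]-6-deoxy-6-iodo-β-D-glucopyranose
Product: 13 1,3-O-[4-(benzyloxy)-1,2-phenylene]-2,4-bis-O-(tert-butyldimethylsilyl)-6-deoxy-6-iodo-β-D-glucopyranose
Conditions: TBSOTf, 2,6-lutidine, CH2Cl2, 0 °C to rt
Reagents that add atoms: tert-butyldimethylsilyl triflate, CC(C)(C)[Si](C)(C)OS(=O)(=O)C(F)(F)F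
Why: Silylation with a silyl triflate and a hindered pyridine forms no alkoxide, so neither the primary iodide nor the anomeric aryloxide is endangered, and double silylation of syn-diaxial O2/O4 is known from 1,6-anhydroglucose.

Step 10
Reactants: 13 1,3-O-[4-(benzyloxy)-1,2-phenylene]-2,4-bis-O-(tert-butyldimethylsilyl)-6-deoxy-6-iodo-β-D-glucopyranose
Product: 14 1,3-O-[4-(benzyloxy)-1,2-phenylene]-2,4-bis-O-(tert-butyldimethylsilyl)-6-deoxy-β-D-xylo-hex-5-enopyranose
Conditions: DBU, THF, reflux
Reagents that add atoms: none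
Why: E2 dehydroiodination of a 6-iodopyranoside to the exocyclic enol ether, helped here by relief of the axial CH2I group that lies syn to O1 and O3.

Step 11
Reactants: 14 1,3-O-[4-(benzyloxy)-1,2-phenylene]-2,4-bis-O-(tert-butyldimethylsilyl)-6-deoxy-β-D-xylo-hex-5-enopyranose
Product: 16 bridged cyclohexanone (C8a ketone; C4a methylene; OTBS at C6 and C8; the 4-(benzyloxy)-1,2-phenylene spans O7, para to OBn, and O5; C5–C8 configured as in the target), via ring-opened titanium enolate/aryloxycarbenium zwitterion 15 (not isolated)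
Conditions: TiCl3(OiPr) [from TiCl4 and Ti(OiPr)4, 3:1], 4 Å molecular sieves, CH2Cl2, −78 °C; aq NaHCO3 quench at −78 °C
Reagents that add atoms: TiCl3(OiPr), CC(C)O[Ti](Cl)(Cl)Cl (held only in 15; nothing of it stays in 16)
Why: Proposed new method: the oxophilic titanium chloride should bind the enol-ether ring oxygen, the endocyclic C1–O5 acetal bond ionises to 15 (carbenium ion at sugar C1, the future C5, held by the aryloxy oxygen, plus the enolate O–C8a=C4a), and the enolate carbon C4a then adds to C5. The closest known reaction is the non-reductive Lewis-acid variant of the Ferrier carbocyclisation, shown with triisobutylaluminium or TiCl3(OiPr) on alkyl 6-deoxyhex-5-enopyranosides with retention of the aglycone, whereas an aryl aglycone that is also tied to O3 has not been tried. The carbocycle closes in a 6-(enolendo)-exo-trig mode and thereby completes the 2,5-dioxabicyclo[4.3.1]decane. C5 is the only new stereocentre and the tether fixes it, because in 15 the cationic carbon sits inside the seven-membered benzodioxepine and the enolate arm hangs from C7, so the three-atom bridge can form only on the face that leaves O5 cis to O7. The step needs endocyclic rather than exocyclic acetal cleavage, and here loss of the aryloxide is unproductive but reversible since it stays tethered and recloses, while the ortho-alkoxy arene, the weakly electron-withdrawing and poorly coordinating silyl ethers and the sp2 sugar C5 (no axial group in the O1/O3-diaxial conformer) all favour the productive ionisation. The reagent carries no transferable hydride, so C8a should stay a ketone, and the cold quench limits β-elimination of the aryloxide.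

Step 12
Reactants: 16 bridged cyclohexanone
Product: 17 trimethylsilyl enol ether of 16 (C4a=C8a, OTMS on C8a)
Conditions: TMSOTf, Et3N, CH2Cl2, 0 °C
Reagents that add atoms: trimethylsilyl triflate, C[Si](C)(C)OS(=O)(=O)C(F)(F)F
Why: Soft enolisation with a silyl triflate and a tertiary amine avoids a free enolate that could expel the β-aryloxide, and because H8 is equatorial in the locked chair (near the carbonyl plane) while C4a offers an axial hydrogen, the C4a=C8a enol ether should form without epimerising C8.

Step 13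
Reactants: 18 2,2,6-trimethyl-4H-1,3-dioxin-4-one; 19 4-methoxybenzyl bromide
Product: 20 6-[2-(4-methoxyphenyl)ethyl]-2,2-dimethyl-4H-1,3-dioxin-4-one
Conditions: LDA, THF/DMPU, −78 °C; then 19, −78 to −20 °C
Reagents that add atoms: none
Why: Vinylogous (γ-selective) alkylation of the lithium dienolate of the dioxinone with a reactive benzylic halide.

Step 14
Reactants: 17 trimethylsilyl enol ether; 20 6-[2-(4-methoxyphenyl)ethyl]-2,2-dimethyl-4H-1,3-dioxin-4-one
Product: 23 pyranone A compound: 2-[2-(4-methoxyphenyl)ethyl]-5,6,7,8-tetrahydrochromen-4-one with OTBS at C6 and C8 and the 4-(benzyloxy)-1,2-phenylene across O5/O7, via acylketene 21 (not isolated), via 8a-silyloxy dihydropyranone cycloadduct 22 (not isolated)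
Conditions: toluene, 110 °C (slow addition of excess 20); then TFA, CH2Cl2, 0 °C
Reagents that add atoms: none
Why: Retro-hetero-Diels–Alder loss of acetone from 20 gives 21, the nucleophilic C4a attacks its ketene carbon while the acyl oxygen closes on C8a (hetero-Diels–Alder reaction of acylketenes with enol ethers), and acid then expels silanol from 22 so that the transient centres C4a and C8a vanish in the γ-pyranone; an open C-acylated triketone would converge on 23 under the same acid.

Step 15
Reactants: 23 pyranone A compound (aryl benzyl ether)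
Product: 24 the corresponding phenol (free OH at the future C8a')
Conditions: H2 (1 atm), Pd/C, EtOAc, rt
Reagents that add atoms: none
Why: Hydrogenolysis of the only benzyl ether left, under mild conditions that γ-pyranone double bonds (as in hydrogenations of styrylchromones) and silyl ethers tolerate.

Step 16
Reactants: 24 phenol
Product: 25 o-iodophenol (iodine at the future C4a', ortho to OH and para to the O5-bearing carbon)
Conditions: NIS (1 equiv), MeCN, 0 °C
Reagents that add atoms: N-iodosuccinimide, O=C1CCC(=O)N1I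
Why: Electrophilic aromatic iodination of a 3,4-dialkoxyphenol, which should follow the sesamol pattern (ortho to OH and para to an alkoxy group) because the other ortho site is wedged between two oxygens and the anisole and pyranone rings are much less nucleophilic.

Step 17
Reactants: 25 o-iodophenol; 26 4-phenyl-1-butyne
Product: 28 6,8-bis-O-TBS-4'-methoxyaquisinenone G, via o-hydroxyaryl ynone 27 (not isolated)
Conditions: PdCl2(dppf) (cat.), CO (10 bar), Et2NH/DMF, 80 °C
Reagents that add atoms: carbon monoxide, [C-]#[O+]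
Why: Carbonylative Sonogashira coupling (oxidative addition to zerovalent palladium, CO insertion, alkynylation) gives 27, and diethylamine relays ring closure through its conjugate adduct so that the phenol closes 6-endo to the chromone rather than 5-exo to an aurone.

Step 18
Reactants: 28 6,8-bis-O-TBS-4'-methoxyaquisinenone G
Product: 29 (+)-4'-methoxyaquisinenone G, (5R,6S,7R,8S)
Conditions: HF·pyridine, THF, 0 °C to rt
Reagents that add atoms: none
Why: Fluoride-driven desilylation under weakly acidic conditions frees O6–H and O8–H without the reduction or strong Lewis acid that could break the allylic C5–O aryl ether or the aryl methyl ether.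

## Compound list

1 | 4-fluoro-3-nitrophenol | Oc1ccc(F)c([N+](=O)[O-])c1 | starting material
2 | 4-(benzyloxy)-1-fluoro-2-nitrobenzene | O=[N+]([O-])c1cc(OCc2ccccc2)ccc1F | intermediate
3 | 1,2:5,6-di-O-isopropylidene-α-D-glucofuranose | CC1(C)O[C@H]2O[C@H]([C@H]3COC(C)(C)O3)[C@H](O)[C@H]2O1 | starting material
4 | 3-O-[4-(benzyloxy)-2-nitrophenyl]-1,2:5,6-di-O-isopropylidene-α-D-glucofuranose | CC1(C)O[C@H]2O[C@H]([C@H]3COC(C)(C)O3)[C@H](Oc3ccc(OCc4ccccc4)cc3[N+](=O)[O-])[C@H]2O1 | intermediate
5 | 3-O-[4-(benzyloxy)-2-nitrophenyl]-D-glucopyranose (anomeric mixture) | OC[C@H]1OC(O)[C@H](O)[C@@H](Oc2ccc(OCc3ccccc3)cc2[N+](=O)[O-])[C@@H]1O | intermediate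
6 | 1,2,4,6-tetra-O-acetyl-3-O-[4-(benzyloxy)-2-nitrophenyl]-β-D-glucopyranose | CC(=O)OC[C@H]1O[C@@H](OC(C)=O)[C@H](OC(C)=O)[C@@H](Oc2ccc(OCc3ccccc3)cc2[N+](=O)[O-])[C@@H]1OC(C)=O | intermediate
7 | 1,2,4,6-tetra-O-acetyl-3-O-[2-amino-4-(benzyloxy)phenyl]-β-D-glucopyranose | CC(=O)OC[C@H]1O[C@@H](OC(C)=O)[C@H](OC(C)=O)[C@@H](Oc2ccc(OCc3ccccc3)cc2N)[C@@H]1OC(C)=O | intermediate
8 | arenediazonium hydrogen sulfate derived from 7 | CC(=O)OC[C@H]1O[C@@H](OC(C)=O)[C@H](OC(C)=O)[C@@H](Oc2ccc(OCc3ccccc3)cc2[N+]#N)[C@@H]1OC(C)=O.OS(=O)(=O)[O-] | intermediate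
9 | 1,2,4,6-tetra-O-acetyl-3-O-[4-(benzyloxy)-2-hydroxyphenyl]-β-D-glucopyranose | CC(=O)OC[C@H]1O[C@@H](OC(C)=O)[C@H](OC(C)=O)[C@@H](Oc2ccc(OCc3ccccc3)cc2O)[C@@H]1OC(C)=O | intermediate
10 | 2,4,6-tri-O-acetyl-1,3-O-[4-(benzyloxy)-1,2-phenylene]-β-D-glucopyranose | CC(=O)OC[C@H]1O[C@H]2Oc3cc(OCc4ccccc4)ccc3O[C@H]([C@H]2OC(C)=O)[C@@H]1OC(C)=O | intermediate
11 | 1,3-O-[4-(benzyloxy)-1,2-phenylene]-β-D-glucopyranose | OC[C@H]1O[C@H]2Oc3cc(OCc4ccccc4)ccc3O[C@H]([C@H]2O)[C@@H]1O | intermediate
12 | 1,3-O-[4-(benzyloxy)-1,2-phenylene]-6-deoxy-6-iodo-β-D-glucopyranose | IC[C@H]1O[C@H]2Oc3cc(OCc4ccccc4)ccc3O[C@H]([C@H]2O)[C@@H]1O | intermediate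
13 | 1,3-O-[4-(benzyloxy)-1,2-phenylene]-2,4-bis-O-TBS-6-deoxy-6-iodo-β-D-glucopyranose | IC[C@H]1O[C@H]2Oc3cc(OCc4ccccc4)ccc3O[C@H]([C@H]2O[Si](C)(C)C(C)(C)C)[C@@H]1O[Si](C)(C)C(C)(C)C | intermediate
14 | 1,3-O-[4-(benzyloxy)-1,2-phenylene]-2,4-bis-O-TBS-6-deoxy-β-D-xylo-hex-5-enopyranose (key-step precursor) | C=C1O[C@H]2Oc3cc(OCc4ccccc4)ccc3O[C@H]([C@H]2O[Si](C)(C)C(C)(C)C)[C@@H]1O[Si](C)(C)C(C)(C)C | intermediate
15 | ring-opened titanium enolate/aryloxycarbenium zwitterion | C=C(O[Ti-](Cl)(Cl)(Cl)OC(C)C)[C@@H](O[Si](C)(C)C(C)(C)C)[C@@H]1Oc2ccc(OCc3ccccc3)cc2[O+]=C[C@@H]1O[Si](C)(C)C(C)(C)C | intermediate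
16 | bridged C8a ketone, 6,8-bis-O-TBS, benzyloxybenzo ring across O5/O7 (key-step product) | C1C(=O)[C@@H](O[Si](C)(C)C(C)(C)C)[C@@H]2Oc3ccc(OCc4ccccc4)cc3O[C@H]1[C@@H]2O[Si](C)(C)C(C)(C)C | intermediate
17 | C4a=C8a trimethylsilyl enol ether of 16 | C1=C(O[Si](C)(C)C)[C@@H](O[Si](C)(C)C(C)(C)C)[C@@H]2Oc3ccc(OCc4ccccc4)cc3O[C@H]1[C@@H]2O[Si](C)(C)C(C)(C)C | intermediate
18 | 2,2,6-trimethyl-4H-1,3-dioxin-4-one | CC1=CC(=O)OC(C)(C)O1 | starting material
19 | 4-methoxybenzyl bromide | COc1ccc(CBr)cc1 | starting material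
20 | 6-[2-(4-methoxyphenyl)ethyl]-2,2-dimethyl-4H-1,3-dioxin-4-one | COc1ccc(CCC2=CC(=O)OC(C)(C)O2)cc1 | intermediate
21 | 5-(4-methoxyphenyl)-3-oxopent-1-en-1-one (acylketene) | COc1ccc(CCC(=O)C=C=O)cc1 | intermediate
22 | 8a-trimethylsilyloxy-4a,8a-dihydropyranone cycloadduct (C4a, C8a undefined) | COc1ccc(CCC2=CC(=O)C3C(O2)(O[Si](C)(C)C)[C@@H](O[Si](C)(C)C(C)(C)C)[C@@H]2Oc4ccc(OCc5ccccc5)cc4O[C@H]3[C@@H]2O[Si](C)(C)C(C)(C)C)cc1 | intermediate
23 | pyranone A compound, aryl benzyl ether, 6,8-bis-O-TBS | COc1ccc(CCc2cc(=O)c3c(o2)[C@@H](O[Si](C)(C)C(C)(C)C)[C@@H]2Oc4ccc(OCc5ccccc5)cc4O[C@H]3[C@@H]2O[Si](C)(C)C(C)(C)C)cc1 | intermediate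
24 | pyranone A compound, free phenol | COc1ccc(CCc2cc(=O)c3c(o2)[C@@H](O[Si](C)(C)C(C)(C)C)[C@@H]2Oc4ccc(O)cc4O[C@H]3[C@@H]2O[Si](C)(C)C(C)(C)C)cc1 | intermediate
25 | pyranone A compound, o-iodophenol | COc1ccc(CCc2cc(=O)c3c(o2)[C@@H](O[Si](C)(C)C(C)(C)C)[C@@H]2Oc4cc(I)c(O)cc4O[C@H]3[C@@H]2O[Si](C)(C)C(C)(C)C)cc1 | intermediate
26 | 4-phenyl-1-butyne | C#CCCc1ccccc1 | starting material
27 | o-hydroxyaryl ynone | COc1ccc(CCc2cc(=O)c3c(o2)[C@@H](O[Si](C)(C)C(C)(C)C)[C@@H]2Oc4cc(C(=O)C#CCCc5ccccc5)c(O)cc4O[C@H]3[C@@H]2O[Si](C)(C)C(C)(C)C)cc1 | intermediate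
28 | 6,8-bis-O-TBS-4'-methoxyaquisinenone G | COc1ccc(CCc2cc(=O)c3c(o2)[C@@H](O[Si](C)(C)C(C)(C)C)[C@@H]2Oc4cc5c(=O)cc(CCc6ccccc6)oc5cc4O[C@H]3[C@@H]2O[Si](C)(C)C(C)(C)C)cc1 | intermediate
29 | (+)-4'-methoxyaquisinenone G | COc1ccc(CCc2cc(=O)c3c(o2)[C@@H](O)[C@@H]2Oc4cc5c(=O)cc(CCc6ccccc6)oc5cc4O[C@H]3[C@@H]2O)cc1 | target

## Step count

Total step count: 18.
Longest linear sequence: 17 (steps 1–12 and 14–18, from 4-fluoro-3-nitrophenol).

## Steps most likely to fail

**Step 11.**
- The aryloxy group supports the cation less well than an alkoxy group, so ionisation may be sluggish.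
- Titanium may sit on the catechol diether oxygens and favour exocyclic cleavage.
- Adventitious acid may protonate the enol ether.
- The product may lose the aryloxide by β-elimination.

The fallback sets out from 14 and uses the classical Ferrier carbocyclisation. Hg(OCOCF3)2 (cat.) in acetone/water should give the β-hydroxy cyclohexanone F1, in which the phenol released from the anomeric carbon stays attached through O7. Ac2O/pyridine followed by DBU should acetylate the phenol and the carbinol and eliminate the β-acetate, giving the cyclohexenone aryl acetate F2. K2CO3 in MeOH then frees the phenoxide, which should close by a 7-exo-trig oxa-Michael addition to C5. That addition is possible only on the face of O7. The fallback comes back to the route at 16.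

**Step 6.**
- Oligomerisation may compete with ring closure.
- The acetyl group may transfer from the activated donor to the phenol.
- The glycosylation may reverse, because the all-axial bridged product is strained.

The fallback sets out from 9 and replaces the cationic closure by a neutral, irreversible SN2-type dehydration. Hydrazine acetate in DMF should remove only the anomeric acetate to give the hemiacetal F3. An intramolecular Mitsunobu glycosylation (PPh3, DIAD, toluene, high dilution) should then displace the anomeric oxyphosphonium group with the tethered phenol. The fallback comes back to the route at 10.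

**Step 14.**
- Approach to C4a is hindered by the axial silyl ethers below and the arene bridge above, so the acylketene may dimerise faster than it is trapped.
- The enol ether may lose its silyl group at 110 °C.

The fallback sets out from 17 and builds the pyranone stepwise at low temperature.
- 5-(4-Methoxyphenyl)pent-2-ynal F4 is made from 4-(4-methoxyphenyl)-1-butyne with nBuLi and DMF.
- F4 is added to 17 in a Mukaiyama aldol reaction (BF3·OEt2, CH2Cl2, −78 °C) to give the propargylic aldol F5.
- Dess–Martin periodinane should oxidise F5 to the 2-alkynoyl ketone F6.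
- AuCl(PPh3)/AgOTf (cat.) should close the enol oxygen on the alkyne in a 6-endo-dig fashion.

The fallback comes back to the route at 23.

## Further compounds

F1 | step 11 | β-hydroxy cyclohexanone with the 4-(benzyloxy)-2-hydroxyphenyl ether on O7 (carbinol centre C5 undefined) | O=C1CC(O)[C@H](O[Si](C)(C)C(C)(C)C)[C@@H](Oc2ccc(OCc3ccccc3)cc2O)[C@@H]1O[Si](C)(C)C(C)(C)C
F2 | step 11 | cyclohexenone (C4a=C5) with the 2-acetoxy-4-(benzyloxy)phenyl ether on O7 | O=C1C=C[C@H](O[Si](C)(C)C(C)(C)C)[C@@H](Oc2ccc(OCc3ccccc3)cc2OC(C)=O)[C@@H]1O[Si](C)(C)C(C)(C)C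
F3 | step 6 | 2,4,6-tri-O-acetyl-3-O-[4-(benzyloxy)-2-hydroxyphenyl]-D-glucopyranose (hemiacetal) | CC(=O)OC[C@H]1OC(O)[C@H](OC(C)=O)[C@@H](Oc2ccc(OCc3ccccc3)cc2O)[C@@H]1OC(C)=O
F4 | step 14 | 5-(4-methoxyphenyl)pent-2-ynal | COc1ccc(CCC#CC=O)cc1
F5 | step 14 | propargylic aldol at C4a of the bridged ketone (C4a and carbinol undefined) | COc1ccc(CCC#CC(O)C2C(=O)[C@@H](O[Si](C)(C)C(C)(C)C)[C@@H]3Oc4ccc(OCc5ccccc5)cc4O[C@H]2[C@@H]3O[Si](C)(C)C(C)(C)C)cc1
F6 | step 14 | 2-alkynoyl ketone (C4a undefined) | COc1ccc(CCC#CC(=O)C2C(=O)[C@@H](O[Si](C)(C)C(C)(C)C)[C@@H]3Oc4ccc(OCc5ccccc5)cc4O[C@H]2[C@@H]3O[Si](C)(C)C(C)(C)C)cc1
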